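Its constants were drawn at random within sensible limits; what happens was integrated by code.

The ratio we shall follow is R, the amount of Q made per amount of Z and L made together, and the share asked for comes straight from it.

in all of them: time 1.5 min

| charge | D | J | remark |
|---|---|---|---|
| south-east | 5.0 mM | 10.0 mM | everything together at the start |
| west | 5.0 mM (fed, over 80 s) | 10.0 mM | all else is in the flask from the start; the feed brings no volume worth counting |
| east | 5.0 mM | 10.0 mM (fed, over 80 s) | all else is in the flask from the start; the feed brings no volume worth counting |

* the flask that comes out highest in share of Z in Z plus Q, or "all alike" when all lie within 1.5 percentage points (south-east / west / east / all alike)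
* share of Z in Z plus Q at the end, south-east
* share of Z in Z plus Q at the end, west
* share of Z in Z plus Q at the end, east

- percent here means D units held: one D2 counts as two
- two of one species on the left: rate k times its square, two consumed each time
- run time (south-east): 1.5 min

    D + J ⇌ D.J (K1 = 79 /M, k1 = 8.6 /M/s)
    J + D.J ⇌ J.D.J (K2 = 58 /M, k2 = 1.3 /M/s)
    D + J → Z (k3 = 1.0 /M/s)
    J + D.J → Q (k4 = 7.2 /M/s)
    Z ⇌ L (K5 = 0.72, k5 = 0.069 /s)
    2 D → D2 (k6 = 0.0056 /M/s)

D meets J in two ways. Directly they give Z, with rate constant k_Z = 1.0 /M/s, and Z then passes to L and back. Or they join to D.J, with forward constant k_f = 8.6 /M/s and equilibrium constant K = 79 /M, so D.J falls back with k_b = k_f/K = 0.109 /s. A second J turns D.J into Q, with k_Q = 7.2 /M/s. We set J.D.J aside as a store that yields neither product.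

Leaving that store aside, a D.J has two exits, first-order constants k_b and k_Q[J]. They are equal at the crossover concentration of J, J_c = k_b/k_Q = 15.1 mM, and the fraction of D.J going on to Q is [J]/(J_c + [J]). With J at 5.00 mM, half its charge in south-east, D.J has a half-life by these two exits of 0.0797 min, short against the 1.5 min run. So we treat it as quasi-steady: it leaves as fast as it forms. Q then grows at k_f[D][J] times that fraction, Z and L together at k_Z[D][J], and [D][J] cancels:

R = (k_f/k_Z)·[J]/(J_c + [J]).

The relaxation half-life of Z and L, 0.0701 min in west, is also short against the run, so with L/Z = K_L = 0.72 the share of Z in Z plus Q is S = 1/(1 + (1 + K_L)R).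

Free J moves during a run, so we commit to guessed mean values: 5.00 mM in south-east, 7.50 mM in west, where D comes in slowly, and 2.50 mM in east, where J does. These give R = 2.14, 2.85 and 1.22, hence S = 21.4%, 16.9% and 32.3%.

The forecast also names east, with 17% in south-east, 14% in west and 22% in east, on the grounds that “feeding J keeps it scarce and favours Z, whereas feeding D keeps J in excess and favours Q”. Its east figure stands below ours.

The simulation gives east as highest, with 20.9% in south-east, 20.4% in west and 27.1% in east. Our reckoning is 5.2 percentage points high in east and 3.5 points low in west.

West ends at 1.50 min with 4.81 mM of free J, less than J_c, and its share is 20.4%. The neighbouring flask, like west but charged with 25 mM of J, ends with 16.5 mM free, a little more than J_c. Putting that J into the same formula gives R = 4.49 and S = 11.5%. The neighbouring flask gives 11.8%.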